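**Assumption (one line):** atom labels used below are C1–C10 for the acid part (C1 ester C=O, C3–C6 oxolane, C7/C8 diol, C9=C10 vinyl) and C11–C34 for the alcohol part (C11 isopropenyl carbon, C12–C15 stereotetrad, C18 ketone, C20–C23 oxolane, C24 ester carbinol, C25–C28 diene, C29 carbinol, C30 methylidene carbon, C31–C34 butyl); small building blocks that carry a silyl protecting group are bought as such.

## Retrosynthetic overview

1. Target ⇐ global desilylation ⇐ ester C1–O–C24 between a bis-silylated oxolane-acetic acid (C1–C10) and the C24 alcohol (C11–C34).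
2. C24–C25 ⇐ chelation-controlled addition of an (E,E)-dienylzinc (from the C25–C34 enyne) to the oxolane-2-carbaldehyde (C11–C24).
3. Key step: the C20–C21 bond and the cis-2,5-oxolane C20–C23 ⇐ 5-exo radical cyclisation of a β-alkoxyvinyl ketone, itself made by oxa-Michael union of a C21–C24 selenide alcohol with the complete C11–C19 ynone.
4. C11–C19 ⇐ two Ipc2B allylborations on methyl 4-oxobutanoate; C25–C34 ⇐ asymmetric alkynylation of 2-butylacrolein, carboalumination, ethynylation.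
5. Ring order: oxolane C3–C6 first (RCM, hydrogenation, Wittig/oxa-Michael; C7/C8 then added by chelation-controlled siloxyallylation), oxolane C20–C23 second (radical step).

## Route

### Part I – acid C1–C10

Step 1
Reactants: 1 (2R)-but-3-ene-1,2-diol
Product: 2 (2R)-1-[(triethylsilyl)oxy]but-3-en-2-ol
Conditions: TESCl (1.05 equiv), imidazole, CH2Cl2, −40 °C
Reagents that add atoms: chlorotriethylsilane (CC[Si](Cl)(CC)CC)
Why: Selective silylation of the less hindered primary hydroxyl; the stereocentre (future C6) comes from the starting diol and is not touched.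

Step 2
Reactants: 2 (2R)-1-[(triethylsilyl)oxy]but-3-en-2-ol; 3 methacryloyl chloride
Product: 4 (2R)-1-[(triethylsilyl)oxy]but-3-en-2-yl 2-methylprop-2-enoate
Conditions: Et3N, DMAP (cat.), CH2Cl2, 0 °C
Reagents that add atoms: none
Why: DMAP-catalysed O-acylation gives the diene needed for ring closure.

Step 3
Reactants: 4 (2R)-1-[(triethylsilyl)oxy]but-3-en-2-yl 2-methylprop-2-enoate
Product: 5 (5R)-3-methyl-5-{[(triethylsilyl)oxy]methyl}furan-2(5H)-one
Conditions: Grubbs II (5 mol%), toluene, 80 °C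
Reagents that add atoms: none
Why: Ring-closing metathesis of an allyl methacrylate to the α-methylbutenolide, driven by loss of ethene.

Step 4
Reactants: 5 (5R)-3-methyl-5-{[(triethylsilyl)oxy]methyl}furan-2(5H)-one
Product: 6 (3R,5R)-3-methyl-5-{[(triethylsilyl)oxy]methyl}oxolan-2-one
Conditions: H2 (1 atm), 5% Rh/Al2O3, EtOAc, rt
Reagents that add atoms: none
Why: Heterogeneous hydrogenation adds H2 to the butenolide face opposite the C5 substituent, giving the 3,5-cis lactone and so setting C4.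

Step 5
Reactants: 6 (3R,5R)-3-methyl-5-{[(triethylsilyl)oxy]methyl}oxolan-2-one
Product: 7 (3R,5R)-3-methyl-5-{[(triethylsilyl)oxy]methyl}oxolan-2-ol (anomer mixture)
Conditions: DIBAL-H (1.1 equiv), CH2Cl2, −78 °C; Rochelle salt
Reagents that add atoms: none
Why: Partial reduction of a γ-lactone to the lactol; the tetrahedral aluminate is stable at −78 °C.

Step 6
Reactants: 7 (3R,5R)-3-methyl-5-{[(triethylsilyl)oxy]methyl}oxolan-2-ol
Product: 9 tert-butyl [(2S,3R,5R)-3-methyl-5-{[(triethylsilyl)oxy]methyl}oxolan-2-yl]acetate, via hydroxy enoate 8 (not isolated)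
Conditions: Ph3P=CHCO2t-Bu, toluene, 80 °C; then DBU (0.2 equiv), rt
Reagents that add atoms: tert-butyl (triphenylphosphoranylidene)acetate (CC(C)(C)OC(=O)C=P(c1ccccc1)(c1ccccc1)c1ccccc1)
Why: Wittig olefination of the open hydroxy aldehyde followed by intramolecular oxa-Michael addition; under DBU equilibration the new centre C3 settles trans to the C4 methyl, which with fixed C4/C6 gives the 3,6-trans oxolane.

Step 7
Reactants: 9 tert-butyl [(2S,3R,5R)-3-methyl-5-{[(triethylsilyl)oxy]methyl}oxolan-2-yl]acetate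
Product: 10 tert-butyl [(2S,3R,5R)-5-formyl-3-methyloxolan-2-yl]acetate
Conditions: (COCl)2 (4 equiv), DMSO (8 equiv), CH2Cl2, −78 → −40 °C; i-Pr2NEt, −78 → 0 °C
Reagents that add atoms: none
Why: Swern oxidation applied directly to a primary TES ether (the chlorosulfonium salt cleaves the silyl ether and oxidises in the same pot), with Hünig's base to avoid epimerisation at C6.

Step 8
Reactants: 11 allyl tert-butyldimethylsilyl ether
Product: 12 (Z)-tributyl{3-[(tert-butyldimethylsilyl)oxy]prop-2-en-1-yl}stannane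
Conditions: s-BuLi, HMPA, THF, −78 °C; Bu3SnCl
Reagents that add atoms: tributyltin chloride (CCCC[Sn](Cl)(CCCC)CCCC)
Why: Deprotonation gives the O–Li-coordinated (Z)-oxyallyl anion, which is stannylated at the γ-carbon (Keck γ-siloxyallylstannane preparation).

Step 9
Reactants: 10 tert-butyl [(2S,3R,5R)-5-formyl-3-methyloxolan-2-yl]acetate; 12 (Z)-tributyl{3-[(tert-butyldimethylsilyl)oxy]prop-2-en-1-yl}stannane
Product: 13 tert-butyl {(2S,3R,5R)-5-[(1S,2S)-2-[(tert-butyldimethylsilyl)oxy]-1-hydroxybut-3-en-1-yl]-3-methyloxolan-2-yl}acetate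
Conditions: MgBr2·OEt2 (3 equiv), CH2Cl2, −20 °C → rt
Reagents that add atoms: none
Why: Keck chelation-controlled allylstannane addition; MgBr2 bridges the ring oxygen and the aldehyde (Cram chelate) so attack gives C6/C7 syn, and the open transition state of the (Z)-γ-siloxy reagent gives C7/C8 syn.

Step 10
Reactants: 13 tert-butyl {(2S,3R,5R)-5-[(1S,2S)-2-[(tert-butyldimethylsilyl)oxy]-1-hydroxybut-3-en-1-yl]-3-methyloxolan-2-yl}acetate
Product: 16 {(2S,3R,5R)-5-[(1S,2S)-2-[(tert-butyldimethylsilyl)oxy]-1-[(triethylsilyl)oxy]but-3-en-1-yl]-3-methyloxolan-2-yl}acetic acid, via silyl ether 14 (not isolated), via silyl ester 15 (not isolated)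
Conditions: TESOTf (4 equiv), 2,6-lutidine, CH2Cl2, 0 °C → rt; then pH 7 buffer/THF
Reagents that add atoms: triethylsilyl trifluoromethanesulfonate (CC[Si](CC)(CC)OS(=O)(=O)C(F)(F)F)
Why: The silyl triflate silylates the C7 hydroxyl and on warming converts the tert-butyl ester into the silyl ester (loss of isobutene), which hydrolyses on work-up; no stereocentre is touched.

### Part II – ynone C11–C19

Step 11
Reactants: 17 methyl 4-oxobutanoate; 18 (E)-but-2-ene
Product: 20 (5S)-5-[(2R)-but-3-en-2-yl]oxolan-2-one, via hydroxy ester 19 (not isolated)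
Conditions: 18, KOt-Bu, n-BuLi, THF, −78 → −45 °C; (+)-Ipc2BOMe [from (−)-α-pinene], −78 °C; BF3·OEt2; 17, −78 °C; NaBO3·4H2O; then p-TsOH (cat.), CH2Cl2, rt
Reagents that add atoms: none
Why: Brown (E)-crotylboration through a closed chair transition state gives the anti C14/C15 pair with C15 fixed as S by the Ipc groups; the γ-hydroxy ester lactonises, which also masks the C15 oxygen.

Step 12
Reactants: 20 (5S)-5-[(2R)-but-3-en-2-yl]oxolan-2-one
Product: 21 (2S)-2-[(2S)-5-oxooxolan-2-yl]propanal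
Conditions: O3, CH2Cl2, −78 °C; PPh3; used crude
Reagents that add atoms: ozone ([O-][O+]=O)
Why: Ozonolysis with neutral reductive work-up cleaves the only alkene; the α-methyl aldehyde is not exposed to base or silica.

Step 13
Reactants: 21 (2S)-2-[(2S)-5-oxooxolan-2-yl]propanal; 22 2-methylbut-2-ene
Product: 23 (5S)-5-[(2R,3R,4S)-3-hydroxy-4,5-dimethylhex-5-en-2-yl]oxolan-2-one
Conditions: 22, KOt-Bu, n-BuLi, THF, −78 → −45 °C; (+)-Ipc2BOMe, −78 °C; BF3·OEt2; 21, −78 °C; NaBO3·4H2O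
Reagents that add atoms: none
Why: Brown-type allylboration with the (Z)-2-methylbut-2-enyl reagent (the 2-methyl homologue of the (Z)-crotyl reagent, from the endo-allylpotassium); the (Z)-geometry gives C12/C13 syn, and the Ipc control matches the intrinsic anti-Felkin preference of (Z)-reagents, giving C13/C14 anti.

Step 14
Reactants: 23 (5S)-5-[(2R,3R,4S)-3-hydroxy-4,5-dimethylhex-5-en-2-yl]oxolan-2-one
Product: 24 (4S,5S,6R,7S)-4,6-dihydroxy-N-methoxy-N,5,7,8-tetramethylnon-8-enamide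
Conditions: MeNH(OMe)·HCl (4 equiv), AlMe3 (4 equiv), CH2Cl2, 0 °C → rt
Reagents that add atoms: N,O-dimethylhydroxylamine hydrochloride (CNOC.Cl)
Why: Weinreb aminolysis of the lactone with the aluminium amide opens the ring without touching any stereocentre.

Step 15
Reactants: 24 (4S,5S,6R,7S)-4,6-dihydroxy-N-methoxy-N,5,7,8-tetramethylnon-8-enamide
Product: 25 (4S,5S,6R,7S)-N-methoxy-N,5,7,8-tetramethyl-4,6-bis[(triethylsilyl)oxy]non-8-enamide
Conditions: TESOTf (2.5 equiv), 2,6-lutidine, CH2Cl2, −78 °C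
Reagents that add atoms: triethylsilyl trifluoromethanesulfonate (CC[Si](CC)(CC)OS(=O)(=O)C(F)(F)F)
Why: Silyl triflate protects both hindered secondary hydroxyls at once and stops relactonisation.

Step 16
Reactants: 25 (4S,5S,6R,7S)-N-methoxy-N,5,7,8-tetramethyl-4,6-bis[(triethylsilyl)oxy]non-8-enamide
Product: 26 (6S,7S,8R,9S)-7,9,10-trimethyl-6,8-bis[(triethylsilyl)oxy]undec-10-en-1-yn-3-one
Conditions: HC≡CMgBr (3 equiv), THF, 0 °C; aq. NH4Cl
Reagents that add atoms: ethynylmagnesium bromide (C#C[Mg]Br)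
Why: Weinreb ketone synthesis; the chelated tetrahedral intermediate prevents over-addition and releases the terminal ynone on quench.

### Part III – enyne C25–C34

Step 17
Reactants: 27 2-butylacrolein (2-methylidenehexanal); 28 ethynyltrimethylsilane
Product: 30 (3S)-4-methylideneoct-1-yn-3-ol, via silyl alkynol 29 (not isolated)
Conditions: Me2Zn (3 equiv), (R,R)-ProPhenol (10 mol%), Ph3PO (20 mol%), toluene, 4 °C; then MeOH, K2CO3 (cat.), rt
Reagents that add atoms: none
Why: Trost ProPhenol dinuclear-zinc asymmetric alkynylation of an enal (1,2-addition) sets C29 by catalyst control; methanolysis removes the C-silyl group in the same pot.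

Step 18
Reactants: 30 (3S)-4-methylideneoct-1-yn-3-ol
Product: 31 (1E,3S)-1-iodo-2-methyl-4-methylideneoct-1-en-3-ol
Conditions: AlMe3 (3 equiv), Cp2ZrCl2 (0.5 equiv), CH2Cl2, 0 °C → rt; then I2, THF, −30 → 0 °C
Reagents that add atoms: trimethylaluminium (C[Al](C)C); iodine (II)
Why: Negishi Zr-catalysed carboalumination adds Me and Al syn across the terminal alkyne (Me to the internal carbon) and iodinolysis retains geometry, giving the (E)-trisubstituted C27=C28 alkene.

Step 19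
Reactants: 31 (1E,3S)-1-iodo-2-methyl-4-methylideneoct-1-en-3-ol
Product: 32 triethyl{[(1E,3S)-1-iodo-2-methyl-4-methylideneoct-1-en-3-yl]oxy}silane
Conditions: TESCl, imidazole, CH2Cl2, 0 °C
Reagents that add atoms: chlorotriethylsilane (CC[Si](Cl)(CC)CC)
Why: Routine silylation of the secondary allylic alcohol.

Step 20
Reactants: 32 triethyl{[(1E,3S)-1-iodo-2-methyl-4-methylideneoct-1-en-3-yl]oxy}silane
Product: 33 triethyl{[(3E,5S)-4-methyl-6-methylidenedec-3-en-1-yn-5-yl]oxy}silane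
Conditions: HC≡CMgBr, ZnBr2, THF, 0 °C; then 32, Pd(PPh3)4 (5 mol%), rt
Reagents that add atoms: ethynylmagnesium bromide (C#C[Mg]Br)
Why: Negishi coupling of ethynylzinc bromide with the alkenyl iodide gives the terminal enyne directly with retention of alkene geometry.

### Part IV – selenide alcohol C21–C24

Step 21
Reactants: 34 (R)-glycidol
Product: 35 (2S)-triethyl(oxiran-2-ylmethoxy)silane
Conditions: TESCl, imidazole, CH2Cl2, 0 °C
Reagents that add atoms: chlorotriethylsilane (CC[Si](Cl)(CC)CC)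
Why: Silylation of the primary alcohol; the epoxide stereocentre (future C23) is untouched (the descriptor changes only through CIP priorities).

Step 22
Reactants: 35 (2S)-triethyl(oxiran-2-ylmethoxy)silane
Product: 36 (2S)-4-(phenylselanyl)-1-[(triethylsilyl)oxy]butan-2-ol
Conditions: (PhSe)2CH2, n-BuLi, THF, −78 °C; then 35, BF3·OEt2, −78 °C, cold quench
Reagents that add atoms: bis(phenylselanyl)methane (C([Se]c1ccccc1)[Se]c1ccccc1)
Why: Se/Li exchange gives PhSeCH2Li, which opens the BF3-activated epoxide at the terminal carbon (SN2) without touching C23; the low temperature and BF3-bound alkoxide suppress silyl migration.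

### Part V – union and endgame

Step 23
Reactants: 36 (2S)-4-(phenylselanyl)-1-[(triethylsilyl)oxy]butan-2-ol; 26 (6S,7S,8R,9S)-7,9,10-trimethyl-6,8-bis[(triethylsilyl)oxy]undec-10-en-1-yn-3-one
Product: 37 (1E,6S,7S,8R,9S)-7,9,10-trimethyl-1-{[(2S)-4-(phenylselanyl)-1-[(triethylsilyl)oxy]butan-2-yl]oxy}-6,8-bis[(triethylsilyl)oxy]undeca-1,10-dien-3-one
Conditions: 36 (1.5 equiv), PMe3 (0.2 equiv), CH2Cl2, 0 °C → rt
Reagents that add atoms: none
Why: Phosphine-catalysed oxa-Michael addition of the secondary alcohol to the terminal ynone (Inanaga conditions) gives the (E)-β-alkoxyvinyl ketone and joins the two fragments through the future ring oxygen.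

Step 24
Reactants: 37 (1E,6S,7S,8R,9S)-7,9,10-trimethyl-1-{[(2S)-4-(phenylselanyl)-1-[(triethylsilyl)oxy]butan-2-yl]oxy}-6,8-bis[(triethylsilyl)oxy]undeca-1,10-dien-3-one
Product: 38 (5S,6S,7R,8S)-6,8,9-trimethyl-1-[(2R,5S)-5-{[(triethylsilyl)oxy]methyl}oxolan-2-yl]-5,7-bis[(triethylsilyl)oxy]dec-9-en-2-one
Conditions: Bu3SnH (1.5 equiv, syringe pump), AIBN (0.2 equiv), benzene (0.01 M), 80 °C
Reagents that add atoms: none
Why: Key step, a Lee-type 5-exo-trig radical cyclisation: the primary C21 radical from the C–SePh bond adds to the alkoxy-bearing carbon of the vinylogous ester through a chair-like transition state with the C23 substituent pseudo-equatorial, forming C20–C21 and setting C20 cis to C23 while the whole C11–C19 chain is already in place.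

Step 25
Reactants: 38 (5S,6S,7R,8S)-6,8,9-trimethyl-1-[(2R,5S)-5-{[(triethylsilyl)oxy]methyl}oxolan-2-yl]-5,7-bis[(triethylsilyl)oxy]dec-9-en-2-one
Product: 39 (2S,5R)-5-{(5S,6S,7R,8S)-6,8,9-trimethyl-2-oxo-5,7-bis[(triethylsilyl)oxy]dec-9-en-1-yl}oxolane-2-carbaldehyde
Conditions: (COCl)2, DMSO, CH2Cl2, −78 → −40 °C; i-Pr2NEt, −78 → 0 °C; used at once
Reagents that add atoms: none
Why: Direct Swern oxidation of the primary TES ether, which is cleaved selectively while the two hindered secondary TES ethers survive.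

Step 26
Reactants: 39 (2S,5R)-5-{(5S,6S,7R,8S)-6,8,9-trimethyl-2-oxo-5,7-bis[(triethylsilyl)oxy]dec-9-en-1-yl}oxolane-2-carbaldehyde; 33 triethyl{[(3E,5S)-4-methyl-6-methylidenedec-3-en-1-yn-5-yl]oxy}silane
Product: 40 (24S)-alcohol: 39 whose CHO has become CH(OH) bearing the (1E,3E,5S)-4-methyl-6-methylidene-5-[(triethylsilyl)oxy]deca-1,3-dien-1-yl group
Conditions: 33, Cp2Zr(H)Cl, CH2Cl2, rt; Me2Zn, toluene, −78 °C; then 39 premixed with EtZnCl (1.5 equiv), −78 → −20 °C
Reagents that add atoms: none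
Why: Wipf hydrozirconation/Zr→Zn transmetalation gives the (E,E)-dienylzinc by syn-addition, and 1,2-addition under zinc-halide chelation of ring oxygen and aldehyde (Cram chelate) forms C24 syn to C23; organozinc leaves the C18 ketone alone.

Step 27
Reactants: 40 (24S)-alcohol; 16 {(2S,3R,5R)-5-[(1S,2S)-2-[(tert-butyldimethylsilyl)oxy]-1-[(triethylsilyl)oxy]but-3-en-1-yl]-3-methyloxolan-2-yl}acetic acid
Product: 41 fully silylated ester (C1–O–C24) of 40 with 16
Conditions: EDC·HCl, DMAP, CH2Cl2, 0 °C → rt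
Reagents that add atoms: none
Why: Steglich esterification of the only free hydroxyl with retention at C24.

Step 28
Reactants: 41 fully silylated ester
Product: 42 target: (1S,2E,4E,6S)-6-hydroxy-1-{(2S,5R)-5-[(5S,6S,7R,8S)-5,7-dihydroxy-6,8,9-trimethyl-2-oxodec-9-en-1-yl]oxolan-2-yl}-5-methyl-7-methylideneundeca-2,4-dien-1-yl {(2S,3R,5R)-5-[(1R,2S)-1,2-dihydroxybut-3-en-1-yl]-3-methyloxolan-2-yl}acetate
Conditions: HF·pyridine, excess pyridine, THF, 0 °C → rt; aq. NaHCO3 quench
Reagents that add atoms: none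
Why: Buffered fluoride removes the four TES and one TBS ethers without base (no retro-oxa-Michael or acyl shift) and with little free acid (limits ketalisation of the C18 ketone by the C13/C15 diol).

## Compound list

1 | (2R)-but-3-ene-1,2-diol | OC[C@H](O)C=C | starting material
2 | (2R)-1-[(triethylsilyl)oxy]but-3-en-2-ol | CC[Si](CC)(CC)OC[C@H](O)C=C | intermediate
3 | methacryloyl chloride | CC(=C)C(Cl)=O | starting material
4 | (2R)-1-[(triethylsilyl)oxy]but-3-en-2-yl 2-methylprop-2-enoate | CC[Si](CC)(CC)OC[C@H](OC(=O)C(C)=C)C=C | intermediate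
5 | (5R)-3-methyl-5-{[(triethylsilyl)oxy]methyl}furan-2(5H)-one | CC[Si](CC)(CC)OC[C@H]1C=C(C)C(=O)O1 | intermediate
6 | (3R,5R)-3-methyl-5-{[(triethylsilyl)oxy]methyl}oxolan-2-one | CC[Si](CC)(CC)OC[C@H]1C[C@@H](C)C(=O)O1 | intermediate
7 | (3R,5R)-3-methyl-5-{[(triethylsilyl)oxy]methyl}oxolan-2-ol (anomer mixture) | CC[Si](CC)(CC)OC[C@H]1C[C@@H](C)C(O)O1 | intermediate
8 | tert-butyl (2E,4R,6R)-6-hydroxy-4-methyl-7-[(triethylsilyl)oxy]hept-2-enoate (not isolated) | CC[Si](CC)(CC)OC[C@H](O)C[C@@H](C)/C=C/C(=O)OC(C)(C)C | intermediate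
9 | tert-butyl [(2S,3R,5R)-3-methyl-5-{[(triethylsilyl)oxy]methyl}oxolan-2-yl]acetate | CC[Si](CC)(CC)OC[C@H]1C[C@@H](C)[C@H](CC(=O)OC(C)(C)C)O1 | intermediate
10 | tert-butyl [(2S,3R,5R)-5-formyl-3-methyloxolan-2-yl]acetate | O=C[C@H]1C[C@@H](C)[C@H](CC(=O)OC(C)(C)C)O1 | intermediate
11 | allyl tert-butyldimethylsilyl ether (TBS-protected allyl alcohol) | C=CCO[Si](C)(C)C(C)(C)C | starting material
12 | (Z)-tributyl{3-[(tert-butyldimethylsilyl)oxy]prop-2-en-1-yl}stannane | CCCC[Sn](CCCC)(CCCC)C/C=C\O[Si](C)(C)C(C)(C)C | intermediate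
13 | tert-butyl {(2S,3R,5R)-5-[(1S,2S)-2-[(tert-butyldimethylsilyl)oxy]-1-hydroxybut-3-en-1-yl]-3-methyloxolan-2-yl}acetate | C=C[C@H](O[Si](C)(C)C(C)(C)C)[C@@H](O)[C@H]1C[C@@H](C)[C@H](CC(=O)OC(C)(C)C)O1 | intermediate
14 | C7-O-triethylsilyl ether of 13, tert-butyl ester (not isolated) | C=C[C@H](O[Si](C)(C)C(C)(C)C)[C@@H](O[Si](CC)(CC)CC)[C@H]1C[C@@H](C)[C@H](CC(=O)OC(C)(C)C)O1 | intermediate
15 | triethylsilyl ester of 16 (not isolated) | C=C[C@H](O[Si](C)(C)C(C)(C)C)[C@@H](O[Si](CC)(CC)CC)[C@H]1C[C@@H](C)[C@H](CC(=O)O[Si](CC)(CC)CC)O1 | intermediate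
16 | {(2S,3R,5R)-5-[(1S,2S)-2-[(tert-butyldimethylsilyl)oxy]-1-[(triethylsilyl)oxy]but-3-en-1-yl]-3-methyloxolan-2-yl}acetic acid | C=C[C@H](O[Si](C)(C)C(C)(C)C)[C@@H](O[Si](CC)(CC)CC)[C@H]1C[C@@H](C)[C@H](CC(=O)O)O1 | intermediate
17 | methyl 4-oxobutanoate | COC(=O)CCC=O | starting material
18 | (E)-but-2-ene | C/C=C/C | starting material
19 | methyl (4S,5R)-4-hydroxy-5-methylhept-6-enoate (not isolated) | COC(=O)CC[C@H](O)[C@H](C)C=C | intermediate
20 | (5S)-5-[(2R)-but-3-en-2-yl]oxolan-2-one | O=C1CC[C@H](O1)[C@H](C)C=C | intermediate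
21 | (2S)-2-[(2S)-5-oxooxolan-2-yl]propanal | O=C1CC[C@H](O1)[C@H](C)C=O | intermediate
22 | 2-methylbut-2-ene | CC=C(C)C | starting material
23 | (5S)-5-[(2R,3R,4S)-3-hydroxy-4,5-dimethylhex-5-en-2-yl]oxolan-2-one | O=C1CC[C@H](O1)[C@H](C)[C@H](O)[C@@H](C)C(C)=C | intermediate
24 | (4S,5S,6R,7S)-4,6-dihydroxy-N-methoxy-N,5,7,8-tetramethylnon-8-enamide | CON(C)C(=O)CC[C@H](O)[C@H](C)[C@H](O)[C@@H](C)C(C)=C | intermediate
25 | (4S,5S,6R,7S)-N-methoxy-N,5,7,8-tetramethyl-4,6-bis[(triethylsilyl)oxy]non-8-enamide | CON(C)C(=O)CC[C@H](O[Si](CC)(CC)CC)[C@H](C)[C@H](O[Si](CC)(CC)CC)[C@@H](C)C(C)=C | intermediate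
26 | (6S,7S,8R,9S)-7,9,10-trimethyl-6,8-bis[(triethylsilyl)oxy]undec-10-en-1-yn-3-one | C#CC(=O)CC[C@H](O[Si](CC)(CC)CC)[C@H](C)[C@H](O[Si](CC)(CC)CC)[C@@H](C)C(C)=C | intermediate
27 | 2-butylacrolein (2-methylidenehexanal) | C=C(CCCC)C=O | starting material
28 | ethynyltrimethylsilane | C#C[Si](C)(C)C | starting material
29 | (3S)-4-methylidene-1-(trimethylsilyl)oct-1-yn-3-ol (not isolated) | C[Si](C)(C)C#C[C@@H](O)C(=C)CCCC | intermediate
30 | (3S)-4-methylideneoct-1-yn-3-ol | C#C[C@@H](O)C(=C)CCCC | intermediate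
31 | (1E,3S)-1-iodo-2-methyl-4-methylideneoct-1-en-3-ol | I/C=C(\C)[C@@H](O)C(=C)CCCC | intermediate
32 | triethyl{[(1E,3S)-1-iodo-2-methyl-4-methylideneoct-1-en-3-yl]oxy}silane | I/C=C(\C)[C@@H](O[Si](CC)(CC)CC)C(=C)CCCC | intermediate
33 | triethyl{[(3E,5S)-4-methyl-6-methylidenedec-3-en-1-yn-5-yl]oxy}silane | C#C/C=C(\C)[C@@H](O[Si](CC)(CC)CC)C(=C)CCCC | intermediate
34 | (R)-glycidol | OC[C@@H]1CO1 | starting material
35 | (2S)-triethyl(oxiran-2-ylmethoxy)silane | CC[Si](CC)(CC)OC[C@@H]1CO1 | intermediate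
36 | (2S)-4-(phenylselanyl)-1-[(triethylsilyl)oxy]butan-2-ol | CC[Si](CC)(CC)OC[C@@H](O)CC[Se]c1ccccc1 | intermediate
37 | (1E,6S,7S,8R,9S)-7,9,10-trimethyl-1-{[(2S)-4-(phenylselanyl)-1-[(triethylsilyl)oxy]butan-2-yl]oxy}-6,8-bis[(triethylsilyl)oxy]undeca-1,10-dien-3-one | CC[Si](CC)(CC)OC[C@@H](O/C=C/C(=O)CC[C@H](O[Si](CC)(CC)CC)[C@H](C)[C@H](O[Si](CC)(CC)CC)[C@@H](C)C(C)=C)CC[Se]c1ccccc1 | intermediate
38 | (5S,6S,7R,8S)-6,8,9-trimethyl-1-[(2R,5S)-5-{[(triethylsilyl)oxy]methyl}oxolan-2-yl]-5,7-bis[(triethylsilyl)oxy]dec-9-en-2-one | CC[Si](CC)(CC)OC[C@@H]1CC[C@H](CC(=O)CC[C@H](O[Si](CC)(CC)CC)[C@H](C)[C@H](O[Si](CC)(CC)CC)[C@@H](C)C(C)=C)O1 | intermediate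
39 | (2S,5R)-5-{(5S,6S,7R,8S)-6,8,9-trimethyl-2-oxo-5,7-bis[(triethylsilyl)oxy]dec-9-en-1-yl}oxolane-2-carbaldehyde | O=C[C@@H]1CC[C@H](CC(=O)CC[C@H](O[Si](CC)(CC)CC)[C@H](C)[C@H](O[Si](CC)(CC)CC)[C@@H](C)C(C)=C)O1 | intermediate
40 | (24S)-alcohol: tris-TES ether of the C11–C34 alcohol part with free C24–OH | O[C@@H](/C=C/C=C(\C)[C@@H](O[Si](CC)(CC)CC)C(=C)CCCC)[C@@H]1CC[C@H](CC(=O)CC[C@H](O[Si](CC)(CC)CC)[C@H](C)[C@H](O[Si](CC)(CC)CC)[C@@H](C)C(C)=C)O1 | intermediate
41 | fully silylated ester (C8-OTBS; C7-, C13-, C15-, C29-OTES) | C=C[C@H](O[Si](C)(C)C(C)(C)C)[C@@H](O[Si](CC)(CC)CC)[C@H]1C[C@@H](C)[C@H](CC(=O)O[C@@H](/C=C/C=C(\C)[C@@H](O[Si](CC)(CC)CC)C(=C)CCCC)[C@@H]2CC[C@H](CC(=O)CC[C@H](O[Si](CC)(CC)CC)[C@H](C)[C@H](O[Si](CC)(CC)CC)[C@@H](C)C(C)=C)O2)O1 | intermediate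
42 | CNP0158416.1 (3S,4R,6R,7R,8S,12S,13R,14S,15S,20R,23S,24S,25E,27E,29S) | C=C[C@H](O)[C@@H](O)[C@H]1C[C@@H](C)[C@H](CC(=O)O[C@@H](/C=C/C=C(\C)[C@@H](O)C(=C)CCCC)[C@@H]2CC[C@H](CC(=O)CC[C@H](O)[C@H](C)[C@H](O)[C@@H](C)C(=C)C)O2)O1 | target

## Totals

Total step count: 28.
Longest linear sequence: 12 steps (17 → 42: steps 11–16, then 23–28).

## Three steps most likely to fail, with fallbacks

**Step 13 (2-methylbut-2-enyl boration of 21).** The reagent is the least documented one in the route, the anti-Felkin sense is required, and 21 is a β-acyloxy aldehyde that can epimerise or eliminate. The fallback sets out from 21 and replaces the one-step isopropenyl installation by a stepwise construction. Brown (Z)-crotylboration with the established (Z)-crotyl-B(Ipc)2 reagent (cis-but-2-ene, n-BuLi/KOt-Bu, (+)-Ipc2BOMe, BF3·OEt2) gives the vinyl homologue (5S)-5-[(2R,3R,4S)-3-hydroxy-4-methylhex-5-en-2-yl]oxolan-2-one F1. Tsuji–Wacker oxidation (PdCl2, CuCl, O2, DMF/H2O) converts the terminal alkene into the methyl ketone (5S)-5-[(2R,3S,4R)-3-hydroxy-4-methyl-5-oxohexan-2-yl]oxolan-2-one F2. Non-basic Takai–Lombardo methylenation (Zn, CH2Br2, TiCl4), which spares the lactone, then gives 23, where the route continues.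

**Step 24 (radical cyclisation of the full vinylogous ester 37).** Tin radicals can add to the enone oxygen and reduce it, the C21 radical can be quenched before closure, and the cis/trans ratio is untested on a substrate of this size. The fallback sets out from 36 and 25, keeps the 5-exo radical closure but runs it on a smaller, non-reducible acceptor and forms the C18–C19 bond afterwards. Addition of 36 to ethynyl p-tolyl sulfone (N-methylmorpholine cat.) gives the (E)-β-alkoxyvinyl sulfone triethyl{[(2S)-2-{[(E)-2-(4-methylbenzenesulfonyl)ethenyl]oxy}-4-(phenylselanyl)butyl]oxy}silane F3. Bu3SnH/AIBN cyclises it to the cis-oxolane sulfone triethyl{[(2S,5R)-5-[(4-methylbenzenesulfonyl)methyl]oxolan-2-yl]methoxy}silane F4. Lithiation (n-BuLi, −78 °C) and acylation with Weinreb amide 25 give the C19-sulfonyl ketone (C19-tosyl derivative of 38, epimer mixture at C19) F5. Reductive desulfonylation (SmI2, THF/MeOH, −78 °C) gives 38, where the route continues.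

**Step 26 (C24 by chelation-controlled dienylzinc addition).** The diastereoselectivity depends on zinc chelation in a molecule with several other Lewis-basic sites. The fallback sets out from 33 and 39 and switches to reagent control. Hydrozirconation of 33 followed by iodine gives the dienyl iodide triethyl{[(1E,3E,5S)-1-iodo-4-methyl-6-methylidenedeca-1,3-dien-5-yl]oxy}silane F6. A Nozaki–Hiyama–Kishi coupling of F6 with 39 (CrCl2, NiCl2 cat., Kishi chiral sulfonamide ligand chosen for the 24S sense; ketone tolerated) gives 40, where the route continues.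

## Further compounds

F1 | step 13 | (5S)-5-[(2R,3R,4S)-3-hydroxy-4-methylhex-5-en-2-yl]oxolan-2-one | O=C1CC[C@H](O1)[C@H](C)[C@H](O)[C@@H](C)C=C
F2 | step 13 | (5S)-5-[(2R,3S,4R)-3-hydroxy-4-methyl-5-oxohexan-2-yl]oxolan-2-one | O=C1CC[C@H](O1)[C@H](C)[C@H](O)[C@@H](C)C(C)=O
F3 | step 24 | triethyl{[(2S)-2-{[(E)-2-(4-methylbenzenesulfonyl)ethenyl]oxy}-4-(phenylselanyl)butyl]oxy}silane | CC[Si](CC)(CC)OC[C@@H](O/C=C/S(=O)(=O)c1ccc(C)cc1)CC[Se]c1ccccc1
F4 | step 24 | triethyl{[(2S,5R)-5-[(4-methylbenzenesulfonyl)methyl]oxolan-2-yl]methoxy}silane | CC[Si](CC)(CC)OC[C@@H]1CC[C@H](CS(=O)(=O)c2ccc(C)cc2)O1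
F5 | step 24 | C19-(4-methylbenzenesulfonyl) derivative of 38 (epimer mixture at C19) | CC[Si](CC)(CC)OC[C@@H]1CC[C@H](C(C(=O)CC[C@H](O[Si](CC)(CC)CC)[C@H](C)[C@H](O[Si](CC)(CC)CC)[C@@H](C)C(C)=C)S(=O)(=O)c2ccc(C)cc2)O1
F6 | step 26 | triethyl{[(1E,3E,5S)-1-iodo-4-methyl-6-methylidenedeca-1,3-dien-5-yl]oxy}silane | I/C=C/C=C(\C)[C@@H](O[Si](CC)(CC)CC)C(=C)CCCC
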